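**Retrosynthetic overview**
1. Target ⇐ acetylation and desilylation ⇐ Z-selective enyne cross-metathesis on the 2-allyl oxocane 22.
2. Oxocane 22 (formed last) ⇐ 5 → 8 ring expansion of tetrahydrofuran 19: the ring oxygen displaces a C6 triflate, then chloride opens the bicyclic oxonium at C9 (two inversions, giving C6–O and C9–Cl).
3. 19 ⇐ two-carbon homologation at C8 (⁻CH2CN), organocatalytic α-chlorination (C7), anti-selective allylation (C6).
4. Tetrahydrofuran ring B (the furanose of 2-deoxy-D-ribose; C9 and C10 from the sugar) ⇐ key C12–C13 bond: sparteine-bound α-lithio carbamate of propan-1-ol (α-oxy carbanion) + lactone carbonyl; lactol reduction sets C12, bromide inversion sets C13.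
5. Ring order: tetrahydrofuran first (from the sugar), a second five-membered ring A only transiently in the oxonium, the oxocane last.

Assumption: atoms carry the acetogenin numbering of the target (C1 = alkyne CH, C6 and C12 = ring carbons next to the ring oxygen, C15 = methyl); TBS = tert-butyldimethylsilyl, TIPS = triisopropylsilyl; (+)-sparteine, the pyrrolidine catalyst and the ruthenium catalyst are bought.

**Step 1**
Reactants: 1 2-deoxy-D-ribose
Product: 2 2-deoxy-D-ribono-1,4-lactone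
Conditions: Br2, H2O, rt, 4 d
Reagents that add atoms: none
Why: Bromine-water oxidation of the aldose hemiacetal (aldose to aldonolactone) gives the γ-lactone and leaves untouched the two carbinol centres that become C10 (S) and C9 (R).

**Step 2**
Reactants: 2 2-deoxy-D-ribono-1,4-lactone
Product: 3 3,5-di-O-TBS-2-deoxy-D-ribono-1,4-lactone
Conditions: TBSCl (2.4 equiv), imidazole, DMF, rt
Reagents that add atoms: tert-butyldimethylsilyl chloride, CC(C)(C)[Si](C)(C)Cl
Why: Silyl ether formation on both hydroxyls makes the lactone compatible with organolithium chemistry and allows the primary position to be unmasked selectively later.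

**Step 3**
Reactants: 4 propan-1-ol; 5 N,N-diisopropylcarbamoyl chloride
Product: 6 propyl N,N-diisopropylcarbamate
Conditions: pyridine, 90 °C
Reagents that add atoms: none
Why: O-Carbamoylation (acyl substitution) installs the dipole-stabilising group that directs the later α-lithiation.

**Step 4**
Reactants: 6 propyl N,N-diisopropylcarbamate; 3 3,5-di-O-TBS-2-deoxy-D-ribono-1,4-lactone
Product: 8 lactol (anomeric mixture) (1S)-1-[(4S,5R)-2-hydroxy-4-(TBS-oxy)-5-(TBS-oxymethyl)oxolan-2-yl]propyl N,N-diisopropylcarbamate, via lithiated carbamate 7 (not isolated)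
Conditions: 6, s-BuLi, (+)-sparteine, Et2O, −78 °C, 5 h; then 3, −78 °C; AcOH quench at −78 °C
Reagents that add atoms: sec-butyllithium, [Li]C(C)CC (its lithium is in 7 only)
Why: Hoppe-type sparteine-mediated asymmetric α-lithiation gives a configurationally stable α-oxy carbanion (a reversed-polarity carbinol synthon) that adds with retention to the lactone carbonyl, joining two carbons that are both electrophilic in the parent aldehyde and lactone; (+)-sparteine removes the pro-R proton so that C13 becomes S, and the tetrahedral adduct survives to the quench so that a single addition gives the lactol.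

**Step 5**
Reactants: 8 lactol
Product: 9 (1S)-1-[(2R,4S,5R)-4-(TBS-oxy)-5-(TBS-oxymethyl)oxolan-2-yl]propyl N,N-diisopropylcarbamate
Conditions: Et3SiH, BF3·OEt2, CH2Cl2, −78 → −40 °C
Reagents that add atoms: none
Why: Ionic hydrogenation of the lactol (silane reduction of the cyclic oxocarbenium ion) delivers hydride on the face cis to the C10 silyloxy group (inside attack on the envelope), giving the 2,5-cis tetrahydrofuran with C12 R, as in β-C-glycoside syntheses from 2-deoxyribonolactone.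

**Step 6**
Reactants: 9 C-glycoside carbamate
Product: 10 (1S)-1-[(2R,4S,5R)-4-(TBS-oxy)-5-(TBS-oxymethyl)oxolan-2-yl]propan-1-ol
Conditions: LiAlH4, THF, reflux; aqueous work-up
Reagents that add atoms: none
Why: Hydride reduction of the carbamate cleaves it to the alcohol and the N-methylamine with retention at C13, since no bond to C13 is broken.

**Step 7**
Reactants: 10 secondary alcohol
Product: 11 (2R,3S,5R)-5-[(1R)-1-bromopropyl]-3-(TBS-oxy)-2-(TBS-oxymethyl)oxolane
Conditions: CBr4, P(n-C8H17)3, toluene, 60 °C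
Reagents that add atoms: tetrabromomethane, BrC(Br)(Br)Br
Why: Appel bromination, an SN2 displacement of the alkoxyphosphonium by bromide, inverts C13 from S (oxygen) to R (bromine).

**Step 8**
Reactants: 11 bis-silyl bromide
Product: 12 [(2R,3S,5R)-5-[(1R)-1-bromopropyl]-3-(TBS-oxy)oxolan-2-yl]methanol
Conditions: camphorsulfonic acid (10 mol %), MeOH–CH2Cl2, 0 °C
Reagents that add atoms: none
Why: Acid-catalysed methanolysis cleaves the unhindered primary silyl ether much faster than the secondary one (selective desilylation).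

**Step 9**
Reactants: 12 primary alcohol
Product: 14 3-[(2R,3S,5R)-5-[(1R)-1-bromopropyl]-3-(TBS-oxy)oxolan-2-yl]propanenitrile, via primary triflate 13 (not isolated)
Conditions: Tf2O, pyridine, CH2Cl2, −78 → −40 °C; then LiCH2CN (MeCN, n-BuLi), THF, −78 °C
Reagents that add atoms: acetonitrile, CC#N; triflic anhydride, O=S(=O)(OS(=O)(=O)C(F)(F)F)C(F)(F)F (its triflyl group is in 13 only)
Why: Sulfonylation of the primary alcohol followed by SN2 alkylation of lithioacetonitrile adds C7 and C6, the primary triflate reacting at −78 °C where the secondary bromide is inert.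

**Step 10**
Reactants: 14 nitrile
Product: 16 3-[(2R,3S,5R)-5-[(1R)-1-bromopropyl]-3-(TBS-oxy)oxolan-2-yl]propanal, via aluminated imine 15 (not isolated)
Conditions: DIBAL-H, CH2Cl2, −78 °C; then 1 M HCl, 0 °C
Reagents that add atoms: water, O; diisobutylaluminium hydride, CC(C)C[AlH]CC(C)C (its aluminium group is in 15 only)
Why: DIBAL-H half-reduction of the nitrile stops at the N-aluminated imine, which hydrolyses to the aldehyde on acidic work-up.

**Step 11**
Reactants: 16 aldehyde
Product: 17 (2S)-3-[(2R,3S,5R)-5-[(1R)-1-bromopropyl]-3-(TBS-oxy)oxolan-2-yl]-2-chloropropanal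
Conditions: N-chlorosuccinimide, trans-2,5-diphenylpyrrolidine (10 mol %; the enantiomer that gives the 7S chloride), CH2Cl2, 0 °C; used crude
Reagents that add atoms: N-chlorosuccinimide, O=C1CCC(=O)N1Cl
Why: Enamine organocatalysis (asymmetric α-chlorination of an aldehyde) sets C7 as S under catalyst control, the remote ring stereocentres having little influence.

**Step 12**
Reactants: 17 α-chloro aldehyde
Product: 19 (2S,3R)-1-[(2R,3S,5R)-5-[(1R)-1-bromopropyl]-3-(TBS-oxy)oxolan-2-yl]-2-chlorohex-5-en-3-ol, via borate ester 18 (not isolated)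
Conditions: allylboronic acid pinacol ester, CH2Cl2, −78 °C → rt; then pH 7 buffer
Reagents that add atoms: allylboronic acid pinacol ester, C=CCB1OC(C)(C)C(C)(C)O1 (its boron group is in 18 only)
Why: Allylboration through a closed six-membered transition state follows the Cornforth (polar Felkin–Anh) model for α-chloro aldehydes and gives the 1,2-anti chlorohydrin, so the new C6 is R (the minor syn isomer is removed by chromatography).

**Step 13**
Reactants: 19 anti-chlorohydrin
Product: 22 tert-butyl{[(2S,3S,5S,6S,8R)-8-[(1R)-1-bromopropyl]-3,5-dichloro-2-(prop-2-en-1-yl)oxocan-6-yl]oxy}dimethylsilane, via secondary triflate 20 (not isolated), via bicyclic oxonium triflate 21 (not isolated)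
Conditions: Tf2O, 2,6-di-tert-butyl-4-methylpyridine, CH2Cl2, −78 → −20 °C; then Bu4NCl, −40 → 0 °C
Reagents that add atoms: tetrabutylammonium chloride, CCCC[N+](CCCC)(CCCC)CCCC.[Cl-]; triflic anhydride, O=S(=O)(OS(=O)(=O)C(F)(F)F)C(F)(F)F (its triflyl group is in 20 and 21 only)
Why: Proposed new method: the triflate of the β-chloro alcohol is displaced by the tetrahydrofuran oxygen five atoms away (5-exo-tet neighbouring-group attack, inversion at C6, allyl on the convex face) to give the cis-fused 1-oxoniabicyclo[3.3.0]octane 21, and chloride then attacks the ring-fusion carbon C9 with inversion (its β-substituents are tied back in the two rings, it carries the less electron-withdrawing β-silyloxy group whereas C6 and C12 carry β-chlorine and a branched β-bromoalkyl group, and cleaving the bond shared by both rings releases the most strain), which turns the 2,5-cis tetrahydrofuran into the 2,8-trans oxocane with C6 S and C9 S; the closest known reaction types are the sulfonate-triggered ring expansion of tetrahydrofurans to oxocanes through bicyclo[3.3.0] oxonium ions and the bromonium-induced ring-expanding etherification of tetrahydrofurans to eight-membered haloethers, the new element being external chloride as the ring-opening nucleophile.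

**Step 14**
Reactants: 23 ethynyl(triisopropyl)silane; 24 vinyl bromide
Product: 25 but-3-en-1-yn-1-yl(triisopropyl)silane
Conditions: Pd(PPh3)2Cl2 (2 mol %), CuI (4 mol %), i-Pr2NH, THF, rt
Reagents that add atoms: none
Why: Sonogashira coupling of the terminal alkyne with the vinyl halide gives the conjugated enyne.

**Step 15**
Reactants: 22 2-allyl oxocane; 25 silyl enyne (3 equiv)
Product: 26 TIPS-protected (Z)-enyne: tert-butyl{[(2S,3S,5S,6S,8R)-8-[(1R)-1-bromopropyl]-3,5-dichloro-2-[(2Z)-5-(triisopropylsilyl)pent-2-en-4-yn-1-yl]oxocan-6-yl]oxy}dimethylsilane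
Conditions: second-generation Grubbs catalyst RuCl2(=CHPh)(H2IMes)(PCy3) (10 mol %), CH2Cl2, 40 °C
Reagents that add atoms: none
Why: Olefin cross-metathesis of a terminal alkene with a conjugated enyne is kinetically Z-selective at the new C3=C4 bond, a known entry to Z-enynes of this family, and tolerates the halides and the silyl ether.

**Step 16**
Reactants: 26 bis-silyl enyne
Product: 27 (2S,3S,5S,6S,8R)-8-[(1R)-1-bromopropyl]-3,5-dichloro-2-[(2Z)-pent-2-en-4-yn-1-yl]oxocan-6-ol
Conditions: Bu4NF, AcOH, THF, 0 °C → rt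
Reagents that add atoms: none
Why: Fluoride-mediated desilylation removes the O-silyl and the alkynyl C-silyl groups together, acetic acid buffering the fluoride so that the secondary halides are not eliminated.

**Step 17**
Reactants: 27 alcohol
Product: 28 (2S,3S,5S,6S,8R)-8-[(1R)-1-bromopropyl]-3,5-dichloro-2-[(2Z)-pent-2-en-4-yn-1-yl]oxocan-6-yl acetate (CNP0251465.2)
Conditions: Ac2O, pyridine, DMAP (cat.), CH2Cl2, 0 °C
Reagents that add atoms: acetic anhydride, CC(=O)OC(C)=O
Why: DMAP-catalysed acylation of the secondary alcohol gives the acetate with retention at C10.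

**Compound list**
1 | 2-deoxy-D-ribose, (3S,4R)-3,4,5-trihydroxypentanal | O=CC[C@H](O)[C@H](O)CO | starting material
2 | 2-deoxy-D-ribono-1,4-lactone, (4S,5R)-4-hydroxy-5-(hydroxymethyl)oxolan-2-one | O=C1C[C@H](O)[C@@H](CO)O1 | intermediate
3 | (4S,5R)-4-(TBS-oxy)-5-(TBS-oxymethyl)oxolan-2-one | O=C1C[C@H](O[Si](C)(C)C(C)(C)C)[C@@H](CO[Si](C)(C)C(C)(C)C)O1 | intermediate
4 | propan-1-ol | CCCO | starting material
5 | N,N-diisopropylcarbamoyl chloride | CC(C)N(C(C)C)C(Cl)=O | starting material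
6 | propyl N,N-diisopropylcarbamate | CCCOC(=O)N(C(C)C)C(C)C | intermediate
7 | (R)-1-lithiopropyl N,N-diisopropylcarbamate, bound to (+)-sparteine (ligand not drawn) | CC[C@@H]([Li])OC(=O)N(C(C)C)C(C)C | intermediate (not isolated)
8 | (1S)-1-[(4S,5R)-2-hydroxy-4-(TBS-oxy)-5-(TBS-oxymethyl)oxolan-2-yl]propyl N,N-diisopropylcarbamate, anomeric mixture | CC[C@H](OC(=O)N(C(C)C)C(C)C)C1(O)C[C@H](O[Si](C)(C)C(C)(C)C)[C@@H](CO[Si](C)(C)C(C)(C)C)O1 | intermediate
9 | (1S)-1-[(2R,4S,5R)-4-(TBS-oxy)-5-(TBS-oxymethyl)oxolan-2-yl]propyl N,N-diisopropylcarbamate | CC[C@H](OC(=O)N(C(C)C)C(C)C)[C@H]1C[C@H](O[Si](C)(C)C(C)(C)C)[C@@H](CO[Si](C)(C)C(C)(C)C)O1 | intermediate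
10 | (1S)-1-[(2R,4S,5R)-4-(TBS-oxy)-5-(TBS-oxymethyl)oxolan-2-yl]propan-1-ol | CC[C@H](O)[C@H]1C[C@H](O[Si](C)(C)C(C)(C)C)[C@@H](CO[Si](C)(C)C(C)(C)C)O1 | intermediate
11 | (2R,3S,5R)-5-[(1R)-1-bromopropyl]-3-(TBS-oxy)-2-(TBS-oxymethyl)oxolane | CC[C@@H](Br)[C@H]1C[C@H](O[Si](C)(C)C(C)(C)C)[C@@H](CO[Si](C)(C)C(C)(C)C)O1 | intermediate
12 | [(2R,3S,5R)-5-[(1R)-1-bromopropyl]-3-(TBS-oxy)oxolan-2-yl]methanol | CC[C@@H](Br)[C@H]1C[C@H](O[Si](C)(C)C(C)(C)C)[C@@H](CO)O1 | intermediate
13 | [(2R,3S,5R)-5-[(1R)-1-bromopropyl]-3-(TBS-oxy)oxolan-2-yl]methyl triflate | CC[C@@H](Br)[C@H]1C[C@H](O[Si](C)(C)C(C)(C)C)[C@@H](COS(=O)(=O)C(F)(F)F)O1 | intermediate (not isolated)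
14 | 3-[(2R,3S,5R)-5-[(1R)-1-bromopropyl]-3-(TBS-oxy)oxolan-2-yl]propanenitrile | CC[C@@H](Br)[C@H]1C[C@H](O[Si](C)(C)C(C)(C)C)[C@@H](CCC#N)O1 | intermediate
15 | N-(diisobutylaluminio)imine of aldehyde 16 | CC[C@@H](Br)[C@H]1C[C@H](O[Si](C)(C)C(C)(C)C)[C@@H](CCC=N[Al](CC(C)C)CC(C)C)O1 | intermediate (not isolated)
16 | 3-[(2R,3S,5R)-5-[(1R)-1-bromopropyl]-3-(TBS-oxy)oxolan-2-yl]propanal | CC[C@@H](Br)[C@H]1C[C@H](O[Si](C)(C)C(C)(C)C)[C@@H](CCC=O)O1 | intermediate
17 | (2S)-3-[(2R,3S,5R)-5-[(1R)-1-bromopropyl]-3-(TBS-oxy)oxolan-2-yl]-2-chloropropanal | CC[C@@H](Br)[C@H]1C[C@H](O[Si](C)(C)C(C)(C)C)[C@@H](C[C@H](Cl)C=O)O1 | intermediate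
18 | pinacol borate ester of alcohol 19 (O–B bond at C6) | CC[C@@H](Br)[C@H]1C[C@H](O[Si](C)(C)C(C)(C)C)[C@@H](C[C@H](Cl)[C@H](OB2OC(C)(C)C(C)(C)O2)CC=C)O1 | intermediate (not isolated)
19 | (2S,3R)-1-[(2R,3S,5R)-5-[(1R)-1-bromopropyl]-3-(TBS-oxy)oxolan-2-yl]-2-chlorohex-5-en-3-ol | CC[C@@H](Br)[C@H]1C[C@H](O[Si](C)(C)C(C)(C)C)[C@@H](C[C@H](Cl)[C@H](O)CC=C)O1 | intermediate
20 | triflate of alcohol 19 (C6–OTf) | CC[C@@H](Br)[C@H]1C[C@H](O[Si](C)(C)C(C)(C)C)[C@@H](C[C@H](Cl)[C@H](OS(=O)(=O)C(F)(F)F)CC=C)O1 | intermediate (not isolated)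
21 | cis-fused 1-oxoniabicyclo[3.3.0]octane triflate: O+ bonded to C6, C9 and C12; ring A = O, C6 (allyl), C7 (Cl), C8, C9; ring B = O, C9, C10 (OTBS), C11, C12 ((1R)-1-bromopropyl) | C=CC[C@H]1[C@@H](Cl)C[C@@H]2[C@@H](O[Si](C)(C)C(C)(C)C)C[C@H]([C@H](Br)CC)[O+]12.[O-]S(=O)(=O)C(F)(F)F | intermediate (not isolated)
22 | tert-butyl{[(2S,3S,5S,6S,8R)-8-[(1R)-1-bromopropyl]-3,5-dichloro-2-(prop-2-en-1-yl)oxocan-6-yl]oxy}dimethylsilane | C=CC[C@@H]1O[C@@H]([C@H](Br)CC)C[C@H](O[Si](C)(C)C(C)(C)C)[C@@H](Cl)C[C@@H]1Cl | intermediate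
23 | ethynyl(triisopropyl)silane | C#C[Si](C(C)C)(C(C)C)C(C)C | starting material
24 | vinyl bromide | C=CBr | starting material
25 | but-3-en-1-yn-1-yl(triisopropyl)silane | C=CC#C[Si](C(C)C)(C(C)C)C(C)C | intermediate
26 | tert-butyl{[(2S,3S,5S,6S,8R)-8-[(1R)-1-bromopropyl]-3,5-dichloro-2-[(2Z)-5-(triisopropylsilyl)pent-2-en-4-yn-1-yl]oxocan-6-yl]oxy}dimethylsilane | CC(C)[Si](C(C)C)(C(C)C)C#C/C=C\C[C@@H]1O[C@@H]([C@H](Br)CC)C[C@H](O[Si](C)(C)C(C)(C)C)[C@@H](Cl)C[C@@H]1Cl | intermediate
27 | (2S,3S,5S,6S,8R)-8-[(1R)-1-bromopropyl]-3,5-dichloro-2-[(2Z)-pent-2-en-4-yn-1-yl]oxocan-6-ol | C#C/C=C\C[C@@H]1O[C@@H]([C@H](Br)CC)C[C@H](O)[C@@H](Cl)C[C@@H]1Cl | intermediate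
28 | (2S,3S,5S,6S,8R)-8-[(1R)-1-bromopropyl]-3,5-dichloro-2-[(2Z)-pent-2-en-4-yn-1-yl]oxocan-6-yl acetate | C#C/C=C\C[C@@H]1O[C@@H]([C@H](Br)CC)C[C@H](OC(C)=O)[C@@H](Cl)C[C@@H]1Cl | target

**Step count and risks**
Total step count: 17 (steps 3 and 14 make the two side partners).
Longest linear sequence: 15 steps, 1 → 2 → 3 → 8 → 9 → 10 → 11 → 12 → 14 → 16 → 17 → 19 → 22 → 26 → 27 → 28.

Most likely to fail:

1. Step 13 (ring expansion). Chloride may open oxonium 21 at C6 or C12 instead of C9, and the β-chloro triflate 20 may ionise slowly or suffer π-participation from the allyl group. The fallback triggers the oxonium with a chloronium ion instead of a sulfonate, so that C6–O and C7–Cl are made together by anti addition to a Z-alkene. It sets out from alcohol 12. Its triflate 13 is alkylated with pent-4-en-1-yn-1-yllithium F5 (from commercial pent-1-en-4-yne and n-BuLi, THF, −78 °C) to give the skipped enyne F6. Semihydrogenation over Pd on CaCO3 poisoned with Pb(OAc)2 (quinoline, H2) gives the (Z)-1,4-diene F7. Chlorodiethylsulfonium hexachloroantimonate, Et2SCl·SbCl6, in MeNO2 at −30 °C chlorinates the Z-alkene, and the ring oxygen closes ring A at C6 to give the oxonium hexachloroantimonate F8. Bu4NCl then opens it at C9, and the route is rejoined at oxocane 22. This fallback still depends on the same regiochemistry of oxonium opening, and the C10 silyl ether oxygen may compete for the chloronium ion.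

2. Step 4 (key C12–C13 bond). The lithiated carbamate may enolise the lactone (with loss of the C10 silyloxy group) rather than add, or add sluggishly. The fallback replaces the chiral α-oxy carbanion by an achiral acyl anion equivalent and sets C13 afterwards by substrate control. It sets out from lactone 3. 2-Ethyl-2-lithio-1,3-dithiane F1 (from commercial 2-ethyl-1,3-dithiane and n-BuLi) adds to 3 to give the dithianyl lactol F2. Et3SiH and BF3·OEt2 reduce it to the 2,5-cis dithianyl tetrahydrofuran F3. MeI and CaCO3 in aqueous MeCN unmask the ethyl ketone F4. Chelation-controlled reduction with Zn(BH4)2 in Et2O at −30 °C gives the anti (13S) alcohol, and the route is rejoined at 10.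

3. Step 15 (Z-enyne cross-metathesis). Z/E selectivity or conversion may be poor. The fallback builds the Z-alkene by olefination and the enyne by coupling. It sets out from 22. Ozonolysis (O3, CH2Cl2, −78 °C; PPh3) gives the aldehyde F9. Stork–Zhao olefination with (iodomethylene)triphenylphosphorane F10 (from (iodomethyl)triphenylphosphonium iodide and NaHMDS, THF, −78 °C) gives the (Z)-vinyl iodide F11. Sonogashira coupling with 23 (Pd(PPh3)4, CuI, i-Pr2NH) retains the alkene geometry, and the route is rejoined at 26.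

**Further compounds**
F1 | step 4 | 2-ethyl-2-lithio-1,3-dithiane | CCC1([Li])SCCCS1
F2 | step 4 | (4S,5R)-2-(2-ethyl-1,3-dithian-2-yl)-4-(TBS-oxy)-5-(TBS-oxymethyl)oxolan-2-ol, anomeric mixture | CCC1(SCCCS1)C2(O)C[C@H](O[Si](C)(C)C(C)(C)C)[C@@H](CO[Si](C)(C)C(C)(C)C)O2
F3 | step 4 | 2,5-cis 5-(2-ethyl-1,3-dithian-2-yl)-3-(TBS-oxy)-2-(TBS-oxymethyl)oxolane | CCC1(SCCCS1)[C@H]2C[C@H](O[Si](C)(C)C(C)(C)C)[C@@H](CO[Si](C)(C)C(C)(C)C)O2
F4 | step 4 | 1-[(2R,4S,5R)-4-(TBS-oxy)-5-(TBS-oxymethyl)oxolan-2-yl]propan-1-one | CCC(=O)[C@H]1C[C@H](O[Si](C)(C)C(C)(C)C)[C@@H](CO[Si](C)(C)C(C)(C)C)O1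
F5 | step 13 | pent-4-en-1-yn-1-yllithium | [Li]C#CCC=C
F6 | step 13 | (2R,3S,5R)-5-[(1R)-1-bromopropyl]-2-(hex-5-en-2-yn-1-yl)-3-(TBS-oxy)oxolane | CC[C@@H](Br)[C@H]1C[C@H](O[Si](C)(C)C(C)(C)C)[C@@H](CC#CCC=C)O1
F7 | step 13 | (2R,3S,5R)-5-[(1R)-1-bromopropyl]-2-[(2Z)-hexa-2,5-dien-1-yl]-3-(TBS-oxy)oxolane | CC[C@@H](Br)[C@H]1C[C@H](O[Si](C)(C)C(C)(C)C)[C@@H](C/C=C\CC=C)O1
F8 | step 13 | oxonium cation of 21 as its hexachloroantimonate | C=CC[C@H]1[C@@H](Cl)C[C@@H]2[C@@H](O[Si](C)(C)C(C)(C)C)C[C@H]([C@H](Br)CC)[O+]12.Cl[Sb-](Cl)(Cl)(Cl)(Cl)Cl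
F9 | step 15 | 2-[(2S,3S,5S,6S,8R)-8-[(1R)-1-bromopropyl]-3,5-dichloro-6-(TBS-oxy)oxocan-2-yl]acetaldehyde | O=CC[C@@H]1O[C@@H]([C@H](Br)CC)C[C@H](O[Si](C)(C)C(C)(C)C)[C@@H](Cl)C[C@@H]1Cl
F10 | step 15 | (iodomethylene)triphenylphosphorane | IC=P(c1ccccc1)(c1ccccc1)c1ccccc1
F11 | step 15 | (2S,3S,5S,6S,8R)-8-[(1R)-1-bromopropyl]-3,5-dichloro-2-[(2Z)-3-iodoprop-2-en-1-yl]-6-(TBS-oxy)oxocane | I/C=C\C[C@@H]1O[C@@H]([C@H](Br)CC)C[C@H](O[Si](C)(C)C(C)(C)C)[C@@H](Cl)C[C@@H]1Cl
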